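**Retrosynthetic overview**
1. Target ⇒ (E)-3-bromo-enynoic acid 9 by anti 5-exo-dig bromolactonization. This forms the only ring, last, and fixes the exocyclic Br cis to C4.
2. 9 ⇒ gem-dibromoacrylic acid 7 by carboxylate-directed mono-alkynylation (C4–C5 bond).
3. 7 ⇒ α-keto ester 5 by gem-dibromo-olefination (C3=C4 bond), then ester cleavage.
4. 5 ⇒ racemic 1-chlorobutyl acetate 3 + an oxalyl monoester chloride by Ni-catalysed enantioconvergent radical acyl cross-coupling (C3–C1′ bond; sets R with the acetate already in place).
5. 3 ⇒ butanal + acetyl chloride.

Assumption: the SMILES is read literally, i.e. (R) at the carbinol carbon and the exocyclic bromine cis to C4 / trans to the ring oxygen (5E).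

**Route**

Step 1
Reactants: 1 butanal; 2 acetyl chloride
Product: 3 rac-1-chlorobutyl acetate
Conditions: ZnCl2 (2 mol %), CH2Cl2, −10 °C → rt; distil
Reagents that add atoms: none (both partners are reactants)
Why: Lewis-acid-catalysed addition of an acyl chloride across the aldehyde C=O (α-chloroalkyl ester formation); the product is deliberately racemic because step 2 is enantioconvergent.

Step 2
Reactants: 3 rac-1-chlorobutyl acetate; 4 tert-butyl chlorooxoacetate
Product: 5 tert-butyl (3R)-3-acetoxy-2-oxohexanoate
Conditions: NiCl2·dme (10 mol %), chiral bis(oxazoline) (12 mol %, enantiomer that delivers R, chosen empirically), Mn powder (3 equiv), 2,6-dimethylbenzoic acid (0.75 equiv), 3 Å MS, THF/DMA 7:3, 0 → 10 °C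
Reagents that add atoms: none (both partners are reactants)
Why: Proposed new method: Ni(0)/BOX adds oxidatively to the acyl chloride, Ni(I) abstracts Cl from either enantiomer of 3 to give the planar α-acetoxybutyl radical, and capture at the chiral acyl–Ni centre followed by reductive elimination from Ni(III) forms the C–C bond and sets (R); the closest known reactions are the Ni/bis(oxazoline) asymmetric reductive acyl cross-coupling of acid chlorides with racemic secondary benzylic chlorides and Ni-catalysed enantioconvergent couplings of racemic α-haloalkyl esters, and the carboxylic acid additive and low temperature limit enolisation of the product.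

Step 3
Reactants: 5
Product: 6 tert-butyl 2-[(1R)-1-acetoxybutyl]-3,3-dibromoprop-2-enoate
Conditions: CBr4, PPh3, Zn dust, CH2Cl2, rt (ylide pre-formed); then 5, 0 °C → rt
Reagents that add atoms: carbon tetrabromide, BrC(Br)(Br)Br
Why: Ramirez gem-dibromo-olefination of the highly electrophilic α-keto ester carbonyl with a pre-formed, weakly basic ylide; the C1′ stereocentre is not touched and becomes a non-enolisable allylic centre.

Step 4
Reactants: 6
Product: 7 2-[(1R)-1-acetoxybutyl]-3,3-dibromoprop-2-enoic acid
Conditions: TFA/CH2Cl2 1:4, 0 °C → rt
Reagents that add atoms: none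
Why: Acidolysis of the tert-butyl ester (isobutylene loss); the secondary acetate on the electron-poor alkene and the vinyl bromides are inert to TFA.

Step 5
Reactants: 7; 8 ethynylmagnesium bromide (transmetalated in situ to ethynylzinc bromide)
Product: 9 (2E)-2-[(1R)-1-acetoxybutyl]-3-bromopent-2-en-4-ynoic acid
Conditions: HC≡CMgBr, ZnBr2, THF, 0 °C; then 7 (2.3 equiv alkynylzinc in total), Pd2(dba)3 (2.5 mol %, no phosphine), THF/NMP, 0 → 23 °C; cold pH 3 work-up
Reagents that add atoms: none beyond reactant 8 (ZnBr2 only transmetalates)
Why: Negishi mono-alkynylation in which the zinc carboxylate directs oxidative addition to the C–Br bond syn to it, so the ethynyl group ends up cis to CO2H (the selectivity is extrapolated from carboxylate-directed couplings of dihalobenzoic acids); copper-, amine- and phosphine-free conditions leave the enynoic acid uncyclised and the allylic acetate un-ionised.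

Step 6
Reactants: 9
Product: 10 acetoxyfimbrolide, (1R)-1-[(5E)-4-bromo-5-(bromomethylidene)-2-oxo-2,5-dihydrofuran-3-yl]butyl acetate
Conditions: NBS (1.1 equiv), KHCO3 (1.2 equiv), MeCN, 0 °C, dark
Reagents that add atoms: N-bromosuccinimide, O=C1CCC(=O)N1Br
Why: 5-exo-dig bromolactonization of a (Z)-disposed enynoic acid (the bromo analogue of the known iodolactonization), in which the carboxylate attacks the internal alkyne carbon anti to Br+, placing the new Br trans to the ring oxygen and cis to C4 as in the target; ionic, dark conditions avoid E/Z scrambling and leave C1′ untouched.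

**Compound list**
1 | butanal | CCCC=O | starting material
2 | acetyl chloride | CC(=O)Cl | starting material
3 | rac-1-chlorobutyl acetate | CCCC(Cl)OC(C)=O | intermediate
4 | tert-butyl chlorooxoacetate (tert-butyl is the carboxyl protecting group) | CC(C)(C)OC(=O)C(=O)Cl | starting material
5 | tert-butyl (3R)-3-acetoxy-2-oxohexanoate | CCC[C@@H](OC(C)=O)C(=O)C(=O)OC(C)(C)C | intermediate
6 | tert-butyl 2-[(1R)-1-acetoxybutyl]-3,3-dibromoprop-2-enoate | CCC[C@@H](OC(C)=O)C(C(=O)OC(C)(C)C)=C(Br)Br | intermediate
7 | 2-[(1R)-1-acetoxybutyl]-3,3-dibromoprop-2-enoic acid | CCC[C@@H](OC(C)=O)C(C(=O)O)=C(Br)Br | intermediate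
8 | ethynylmagnesium bromide | C#C[Mg]Br | starting material
9 | (2E)-2-[(1R)-1-acetoxybutyl]-3-bromopent-2-en-4-ynoic acid | CCC[C@@H](OC(C)=O)/C(C(=O)O)=C(\Br)C#C | intermediate
10 | acetoxyfimbrolide | CCC[C@@H](OC(C)=O)C1=C(Br)/C(=C\Br)OC1=O | target

**Step count**
Total steps: 6. Longest linear sequence: 6 (1 → 3 → 5 → 6 → 7 → 9 → 10).

**Three steps most likely to fail, with fallbacks**
- **Step 2** (decarbonylation of the oxalyl–Ni intermediate, modest ee, or enolisation of 5). Fallback: keep the Ni radical coupling of 3 but use 3,4-dibromofuran as the sp2 partner (symmetrical, mono-alkenylation gives a configurationally robust acetate). Then formylate next to Br, open the ring through the tosylhydrazone-derived 2-furylcarbene to the (Z)-bromo-enynal, and oxidise (Pinnick) to 9.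
- **Step 3** (epimerisation of the α-acetoxy α-keto ester or sluggish olefination). Fallback: olefinate 5 with the neutral stabilised ylide Ph3P=C(Br)CHO to the bromo-enal. After tert-butyl cleavage the cis isomer is trapped as the cyclic pseudo-acid (4-bromo-5-hydroxybutenolide, ring-enforced geometry), and Seyferth–Gilbert homologation of its aldehyde form gives 9, bypassing step 5.
- **Step 5** (wrong bromine reacts, double alkynylation, or premature cyclisation). Fallback: run a Pd/Cu Sonogashira–lactonization cascade on 7 with trimethylsilylacetylene, which only the syn-bromine product can complete, to the (Z)-5-(trimethylsilylmethylidene) lactone. Then add Br2 and eliminate Me3SiBr (net inversion) to obtain the E-bromide.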